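Flavone numbering is used for the chromenone (rings A, B, C); the lactone atoms carry primes (O1', C2' carbonyl, C3', C4', C5').

## Analysis of the target

The target is a flavone: benzo ring A is fused to the 4-pyranone ring C, which carries the phenyl ring B at C2. Ring A bears a methoxy group at C7 and, at C8, the C3' carbon of a 5,5-dimethylfuran-2(5H)-one. There is no stereocentre, and the C8–C3' axis is not expected to be configurationally stable, so the problem is one of constitution only. The sensitive groups are the butenolide (Michael acceptor at C4', acylating agent at C2'), the pyranone (opened by nucleophiles at C2) and, in partly saturated precursors, the enol ether at C7. The difficulty is C8: it is the most hindered position of ring A, wedged between C7–OMe and C8a–O1, it competes with C6 in any functionalisation of an aromatic 7-oxygenated flavone, and it must carry an electron-poor, base-sensitive sp2 substituent. The plan rests on the fact that C8 lies between the two oxygen-bearing carbons C7 and C8a while C5 and C6 are unsubstituted. With the C5–C6 bond saturated, ring A is the methyl enol ether of a 2-substituted six-membered 1,3-diketone: C8 is the carbon between the oxygenated carbons, C8a is the free ketone whose oxygen becomes O1, the α' carbon of that ketone is C4a, and C5–C6 is an ethano bridge that can be dehydrogenated last.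

## Retrosynthetic reasoning

**13 ⇒ 12.** The last operation changes only the oxidation level: the C5=C6 double bond is removed, leaving the 5,6-dihydro compound 12. This comes first in the analysis because it makes C4a an enolisable carbon one stage earlier, and because a partly saturated ring A has no position that competes with C8. Forward, a hydride must leave C5 and a proton C6. The cation formed is the arenium ion of 13, stabilised by the C7 methoxy group and O1, so a quinone oxidant should suffice and the lactone is not at risk.

**12 ⇒ 8 + 10 (through 11).** Ring C is removed by cutting O1–C2 and C4a–C4. O1–C2 is the bond an enol oxygen forms on adding to a carbonyl-conjugated alkyne, which leads to the alkynyl diketone 11. C4a–C4 is the bond between a ketone α-carbon and an acyl group, which leads to ketone 8 and Weinreb amide 10. These bonds are chosen over C4–C3 or the C2–phenyl bond because 10 delivers ring B and three ring C carbons in one piece at the right oxidation level. In 8 the carbon to be acylated is the α' carbon of a vinylogous ester, exactly where a kinetic enolate forms. Forward, the enolate must be acylated once on carbon, and the oxygen must then close the six-membered and not the five-membered ring.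

**8 ⇒ 2 + 7.** The C8–C3' bond joins two sp2 carbons, each α to a carbonyl group, and is cut to the α-iodo enone 2 and the α-stannyl butenolide 7. This detaches the lactone complete with its gem-dimethyl group and double bond, so nothing of it has to be built on a sensitive intermediate. The iodide fixes the attachment at the carbon between the two oxygenated carbons by constitution. Forward, two hindered, electron-poor partners must be joined under neutral conditions, which points to a Stille coupling.

**2 ⇒ 1.** The C–I bond is cut. The carbon between the oxygenated carbons of the commercial vinylogous ester 1 is its only nucleophilic carbon, so electrophilic iodination should be regiospecific.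

**7 ⇒ 5 (through 6).** The C–Sn bond and the lactone C–O bond are cut. Syn addition of H–Sn across the triple bond of ynoate 5 puts tin α to the ester and places the ester cis to the carbinol in 6, the geometry needed for lactonisation.

**5 ⇒ 3 + 4.** The C4'–C5' bond is cut. Addition of the acetylide of ester 3 to ketone 4 installs the gem-dimethyl carbinol in one step from two bulk chemicals.

**10 ⇒ 9.** The amide C–N bond of 10 is cut, which leads back to acid 9; forward, a standard amide coupling of 9 gives 10.

## Alternatives that were turned down

**Alternative 1:** Here C8–C3' and O1'–C5' are disconnected together. This leads from the 7-O-demethyl compound 3-(7-hydroxy-4-oxo-2-phenyl-4H-chromen-8-yl)-5,5-dimethylfuran-2(5H)-one A2 back to the aryl propargyl ether 4-methyl-4-[(4-oxo-2-phenyl-4H-chromen-7-yl)oxy]pent-2-ynoic acid A1.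
- Forward key step: heating A1 should trigger an aromatic propargyl Claisen shift to C8. After rearomatisation the 2-aryl-2,3-allenoic acid would add its carboxyl group to the allene terminus, giving A2; O-methylation of A2 would finish.
- For: it is the shortest route. It starts from an intact flavone, uses the C7 oxygen as a tether to deliver carbon to C8, builds the C–C bond and the lactone in one cascade and needs no late oxidation.
- Against: the o-allenyl phenol formed after the shift normally undergoes a 1,5-hydrogen shift and oxa-6π-electrocyclisation. Here that would give the isomeric pyranochromene acid 8,8-dimethyl-4-oxo-2-phenyl-4H,8H-pyrano[2,3-f]chromene-10-carboxylic acid A3, whereas lactonisation of an allenoic acid usually needs a catalyst. A3 is an isomer of A2, and nothing in a purely thermal reaction would steer the allene away from A3.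
- Against: the shift to C6 is not excluded, although bond fixation in the chromone favours C8.
- Against: A1 is hard to reach. Copper-catalysed tertiary propargyl ether formation requires a terminal alkyne, so the carboxyl group would have to be added by acetylide chemistry next to a pyranone, and ynoic acids decarboxylate on heating.
- Comparison: Alternative 1 is stronger on step count and avoids tin and the oxidation. The chosen route offers instead a C8 attachment fixed by constitution and ring closures in which no second nucleophile competes.

**Alternative 2:** Ring A and the first carbon of the C8 substituent would come from an aryne. The aryne precursor is 3-methoxy-2-(trimethylsilyl)phenyl trifluoromethanesulfonate A4, and its partner is 3-methylbut-2-enoic acid A5. Together with fluoride, A4 and A5 should give 5-methoxy-2,2-dimethylchroman-4-one A6.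
- Forward key step: fluoride releases 3-methoxybenzyne from A4. The carboxylate oxygen of A5 adds to the aryne carbon remote from the methoxy group, and the aryl anion takes the acyl carbon (formal C–O insertion). The resulting o-hydroxyaryl enone closes by oxa-Michael addition to A6.
- For: the methoxy group of A4 dictates the regiochemistry, so the contiguous OMe / carbon / oxygen pattern of C7, C8 and C8a is laid down in one precedented step from simple materials.
- Against: A6 has the right atoms in the wrong connectivity. The CMe2 carbon is bound to the future O1 instead of a lactone oxygen, and the lactone carbonyl carbon C2' is missing, because A5 supplies only four of the five lactone ring atoms.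
- Against: repair would need a one-carbon homologation at the ketone carbon and an isomerisation of the resulting chromene acid into a hydroxyaryl butenolide, which is the same isomer problem as in Alternative 1.
- Against: all of ring C would still have to be built by ortho-acylation at C4a, in competition with C6, and a diketone cyclisation.
- Comparison: Alternative 2 is stronger in the precedent and regiocontrol of its key step. The chosen route is far more convergent, with ring B and ring C arriving in one step and the lactone arriving complete.

**Alternative 3:** Ring A would be formed last by cutting C4a–C5. Racemic methyl 6,6-dimethoxy-4-oxo-3-(4-oxo-6-phenyl-4H-pyran-2-yl)hexanoate A7 would lead to methyl 2-(7-hydroxy-4-oxo-2-phenyl-4H-chromen-8-yl)acetate A8.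
- Forward key step: acid frees the aldehyde of A7, pyranone C3 attacks it, and loss of water with enolisation of the C7 ketone aromatises ring A to give A8.
- For: the fold follows polyketide logic and the benzene ring arises without an oxidant. The chain constitution fixes the 7-OH and the C8 carbon substituent, and ring C is a robust preformed pyranone.
- Against: pyranone C3 is a weak nucleophile. The unmasked β-keto aldehyde has more acidic sites (the methylene between the carbonyls, the methine at the future C8) that can enolise, eliminate methanol or condense intermolecularly.
- Against: A7 needs a multistep assembly and carries a stereocentre that is destroyed.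
- Against: after the key step the acetate arm of A8 must still be turned into the dimethylbutenolide (C4', C5', gem-dimethyl, double bond) and the phenol methylated.
- Comparison: Alternative 3 is as good or better in avoiding an oxidation. The chosen route is shorter and does not have to construct the lactone on the finished flavone.

Key step: step 6

Remark: compounds 1, 3, 4 and 9 are taken to be commercial, and 11 is written as its enol tautomer.

## Route

**Step 1**
Reactants: 1 3-methoxycyclohex-2-en-1-one
Product: 2 2-iodo-3-methoxycyclohex-2-en-1-one
Conditions: NIS, CH2Cl2, 0 °C → rt, dark
Reagents that add atoms: N-iodosuccinimide, O=C1CCC(=O)N1I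
Why: Electrophilic α-iodination of a vinylogous ester; C2 is the only nucleophilic carbon (β-position of the enol ether), and loss of the C2 proton restores the conjugated enone.

**Step 2**
Reactants: 3 ethyl propiolate; 4 acetone
Product: 5 ethyl 4-hydroxy-4-methylpent-2-ynoate
Conditions: n-BuLi, THF, −78 °C; then 4, −78 °C; AcOH, −78 °C
Reagents that add atoms: none
Why: Acetylide addition to a ketone; the lithiated propiolate adds 1,2 to acetone, and the low temperature throughout, including the quench, suppresses self-condensation of the lithiated ester and retro-addition.

**Step 3**
Reactants: 5 ethyl 4-hydroxy-4-methylpent-2-ynoate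
Product: 7 5,5-dimethyl-3-(tributylstannyl)furan-2(5H)-one, via open-chain stannyl hydroxy enoate 6 (not isolated)
Conditions: Bu3SnH, Pd(PPh3)4 (cat.), THF, 0 °C → rt; then PPTS (cat.), toluene, 60 °C
Reagents that add atoms: tributyltin hydride, CCCC[SnH](CCCC)CCCC
Why: Palladium-catalysed hydrostannation of an alkynoate is a syn addition that puts hydrogen on the β-carbon and tin α to the ester, so ester and carbinol are cis in 6; mild acid then closes the lactone by transesterification, helped by the gem-dimethyl group, with loss of ethanol.

**Step 4**
Reactants: 2 2-iodo-3-methoxycyclohex-2-en-1-one; 7 5,5-dimethyl-3-(tributylstannyl)furan-2(5H)-one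
Product: 8 3-(2-methoxy-6-oxocyclohex-1-en-1-yl)-5,5-dimethylfuran-2(5H)-one
Conditions: Pd(PPh3)4 (cat.), CuI (cat.), CsF, DMF, 45 °C
Reagents that add atoms: none
Why: Stille coupling; zerovalent palladium inserts readily into the C–I bond of the α-iodo enone, CuI and fluoride speed up transmetallation from the hindered α-stannyl lactone and remove tin as Bu3SnF, and the neutral medium leaves the lactone and the enol ether untouched.

**Step 5**
Reactants: 9 3-phenylprop-2-ynoic acid
Product: 10 N-methoxy-N-methyl-3-phenylprop-2-ynamide
Conditions: MeNHOMe·HCl, EDC·HCl, N-methylmorpholine, CH2Cl2, 0 °C → rt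
Reagents that add atoms: N,O-dimethylhydroxylamine hydrochloride, CNOC.Cl
Why: Carbodiimide-mediated amide formation; at low temperature the activated acid should be intercepted at the acyl carbon by the weakly basic amine faster than the amine adds to the triple bond.

**Step 6**
Reactants: 8 3-(2-methoxy-6-oxocyclohex-1-en-1-yl)-5,5-dimethylfuran-2(5H)-one; 10 N-methoxy-N-methyl-3-phenylprop-2-ynamide
Product: 12 3-(7-methoxy-4-oxo-2-phenyl-5,6-dihydro-4H-chromen-8-yl)-5,5-dimethylfuran-2(5H)-one, via enolised alkynyl diketone 11 (not isolated)
Conditions: LiN(SiMe3)2 (2.1 equiv), THF, −78 °C; then 10, −78 → −30 °C; AcOH, pH 7 work-up; crude 11, TfOH (cat.), CH2Cl2, 0 °C → rt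
Reagents that add atoms: none
Why: LiN(SiMe3)2 at −78 °C should remove a proton from the CH2 next to the ketone of 8 (the α' position, future C4a) faster than from the γ-CH2 next to the enol ether carbon, giving the cross-conjugated kinetic enolate as in Stork–Danheiser chemistry of 3-alkoxycyclohexenones. This enolate adds through carbon to the amide carbonyl of 10 (Claisen-type C-acylation by a Weinreb amide, forming C4a–C4); the lithium-chelated tetrahedral adduct, or after its collapse the diketonate formed with the second equivalent of base, cannot be acylated again. Protonation gives 11, in which the ring carbonyl is enolised and hydrogen-bonded to the ynone. Under anhydrous acid the ynone is activated at oxygen, positive charge builds up on the alkyne carbon bearing phenyl, and the enol oxygen on the future C8a adds there: a 6-endo-dig oxa-Michael closure that forms O1–C2 and ring C, the closest known reactions being the acid-promoted cyclisations of alkynyl 1,3-diketones to 4-pyranones and of o-hydroxyaryl ynones to flavones. No stereocentre is formed. The step needs α' over γ deprotonation (kinetic control with a hindered amide base at low temperature), C- over O-acylation and 1,2- over 1,4-addition to the ynamide (hard lithium enolate, chelating N-methoxy amide), and 6-endo over 5-exo closure (polarisation of the ynone towards its benzylic β-carbon under Brønsted acid, with no π-acidic metal present). The substrate secures the rest: the 5,5-dimethylbutenolide has no enolisable hydrogen, attack of the enolate on the lactone carbonyl would be a disfavoured 5-(enolendo)-exo-trig closure, the ring ketone is the only oxygen that can reach the alkyne, and exclusion of water in the acid stage protects the C7 enol ether.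

**Step 7**
Reactants: 12 3-(7-methoxy-4-oxo-2-phenyl-5,6-dihydro-4H-chromen-8-yl)-5,5-dimethylfuran-2(5H)-one
Product: 13 3-(7-methoxy-4-oxo-2-phenyl-4H-chromen-8-yl)-5,5-dimethylfuran-2(5H)-one
Conditions: DDQ, 1,4-dioxane, rt → 80 °C
Reagents that add atoms: none
Why: Quinone dehydrogenation; DDQ should abstract hydride from C5 to give the C6-protonated arenium ion of the product, stabilised by C7–OMe and O1, and loss of the C6 proton aromatises ring A, while the lactone, pyranone and phenyl ring offer no comparably hydridic C–H bond.

## Compound list

1 | 3-methoxycyclohex-2-en-1-one | COC1=CC(=O)CCC1 | starting material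
2 | 2-iodo-3-methoxycyclohex-2-en-1-one | COC1=C(I)C(=O)CCC1 | intermediate
3 | ethyl propiolate (ethyl prop-2-ynoate) | CCOC(=O)C#C | starting material
4 | acetone (propan-2-one) | CC(C)=O | starting material
5 | ethyl 4-hydroxy-4-methylpent-2-ynoate | CCOC(=O)C#CC(C)(C)O | intermediate
6 | ethyl (E)-4-hydroxy-4-methyl-2-(tributylstannyl)pent-2-enoate (formed and consumed in step 3) | CCOC(=O)/C([Sn](CCCC)(CCCC)CCCC)=C\C(C)(C)O | intermediate
7 | 5,5-dimethyl-3-(tributylstannyl)furan-2(5H)-one | CCCC[Sn](CCCC)(CCCC)C1=CC(C)(C)OC1=O | intermediate
8 | 3-(2-methoxy-6-oxocyclohex-1-en-1-yl)-5,5-dimethylfuran-2(5H)-one | COC1=C(C2=CC(C)(C)OC2=O)C(=O)CCC1 | intermediate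
9 | 3-phenylprop-2-ynoic acid (phenylpropiolic acid) | OC(=O)C#Cc1ccccc1 | starting material
10 | N-methoxy-N-methyl-3-phenylprop-2-ynamide | CON(C)C(=O)C#Cc1ccccc1 | intermediate
11 | 3-[6-hydroxy-2-methoxy-5-(3-phenylprop-2-ynoyl)cyclohexa-1,5-dien-1-yl]-5,5-dimethylfuran-2(5H)-one (enol tautomer; formed and consumed in step 6) | COC1=C(C2=CC(C)(C)OC2=O)C(O)=C(CC1)C(=O)C#Cc1ccccc1 | intermediate
12 | 3-(7-methoxy-4-oxo-2-phenyl-5,6-dihydro-4H-chromen-8-yl)-5,5-dimethylfuran-2(5H)-one | COC1=C(C3=CC(C)(C)OC3=O)C2=C(CC1)C(=O)C=C(c4ccccc4)O2 | intermediate
13 | 3-(7-methoxy-4-oxo-2-phenyl-4H-chromen-8-yl)-5,5-dimethylfuran-2(5H)-one | COc1ccc2c(=O)cc(-c3ccccc3)oc2c1C1=CC(C)(C)OC1=O | target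

## Step count and least certain steps

Total step count: 7. Longest linear sequence: 5 steps (steps 2, 3, 4, 6, 7).

**Step 6 (key step).**
- Risk: the acylation may stall or go astray. The acylated product can transfer a proton to unreacted enolate, the enolate or the amide base can attack the β-carbon of the ynamide, and O-acylation is possible. In the second stage, traces of water would hydrolyse the C7 enol ether, and closure through the 5-exo mode cannot be ruled out.
- Fallback: it sets out from 8. The same kinetic enolate (one equivalent of LiN(SiMe3)2) is added to 3-phenylprop-2-ynal, a far more electrophilic acceptor whose alkoxide adduct is not acidic. This gives the aldol 3-[5-(1-hydroxy-3-phenylprop-2-yn-1-yl)-2-methoxy-6-oxocyclohex-1-en-1-yl]-5,5-dimethylfuran-2(5H)-one F1. Oxidation of the carbinol of F1 with Dess–Martin periodinane comes back to the route at 11, which is closed to 12 as in step 6.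

**Step 4.**
- Risk: transmetallation from the hindered, electron-poor α-stannyl lactone onto a palladium centre flanked by carbonyl and methoxy groups may be slow, so that protodestannylation and homocoupling of the stannane take over.
- Fallback: it sets out from 2 and builds the lactone on the ring instead of coupling it preformed. Sonogashira coupling with 2-methylbut-3-yn-2-ol (PdCl2(PPh3)2, CuI, Et3N) attaches an unhindered sp carbon and gives 2-(3-hydroxy-3-methylbut-1-yn-1-yl)-3-methoxycyclohex-2-en-1-one F2. Palladium-catalysed cyclocarbonylation of the tertiary alkynol F2 (CO/H2, Pd2(dba)3, 1,4-bis(diphenylphosphino)butane, CH2Cl2, 95 °C) places the carbonyl carbon on the alkyne carbon bound to the ring and comes back to the route at 8.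

**Step 3.**
- Risk: the C–Sn bond may be lost by protonolysis during the acid-mediated lactonisation, or ring closure of the tertiary alcohol may be incomplete.
- Fallback: it sets out from 6, isolated after the hydrostannation without acid treatment. Stille coupling of 6 with 2 under the conditions of step 4 gives ethyl (Z)-4-hydroxy-2-(2-methoxy-6-oxocyclohex-1-en-1-yl)-4-methylpent-2-enoate F3. The lactone of F3 is then closed after the tin has gone (DBU (cat.), toluene, 60 °C), coming back to the route at 8.

**Step 7.**
- Risk: hydride abstraction may be slow because the developing cation is cross-conjugated with the C4 carbonyl, and forcing conditions could bring over-oxidation or addition of the quinone to the enol ether.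
- Fallback: it sets out from 11, isolated after the acylation stage of step 6, and reverses the order of events. The more electron-rich enol 11 is dehydrogenated with DDQ to the o-hydroxyaryl ynone 3-[2-hydroxy-6-methoxy-3-(3-phenylprop-2-ynoyl)phenyl]-5,5-dimethylfuran-2(5H)-one F4. Acid-promoted 6-endo closure of F4 (TfOH, CH2Cl2), the standard flavone ring closure, comes back to the route at 13.

## Further compounds

F1 | step 6 | 3-[5-(1-hydroxy-3-phenylprop-2-yn-1-yl)-2-methoxy-6-oxocyclohex-1-en-1-yl]-5,5-dimethylfuran-2(5H)-one (mixture of diastereomers, each racemic) | COC1=C(C2=CC(C)(C)OC2=O)C(=O)C(CC1)C(O)C#Cc1ccccc1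
F2 | step 4 | 2-(3-hydroxy-3-methylbut-1-yn-1-yl)-3-methoxycyclohex-2-en-1-one | COC1=C(C#CC(C)(C)O)C(=O)CCC1
F3 | step 3 | ethyl (Z)-4-hydroxy-2-(2-methoxy-6-oxocyclohex-1-en-1-yl)-4-methylpent-2-enoate | CCOC(=O)/C(C1=C(OC)CCCC1=O)=C\C(C)(C)O
F4 | step 7 | 3-[2-hydroxy-6-methoxy-3-(3-phenylprop-2-ynoyl)phenyl]-5,5-dimethylfuran-2(5H)-one | COc1ccc(C(=O)C#Cc2ccccc2)c(O)c1C1=CC(C)(C)OC1=O
A1 | alternative 1 | 4-methyl-4-[(4-oxo-2-phenyl-4H-chromen-7-yl)oxy]pent-2-ynoic acid | OC(=O)C#CC(C)(C)Oc1ccc2c(=O)cc(-c3ccccc3)oc2c1
A2 | alternative 1 | 3-(7-hydroxy-4-oxo-2-phenyl-4H-chromen-8-yl)-5,5-dimethylfuran-2(5H)-one | Oc1ccc2c(=O)cc(-c3ccccc3)oc2c1C1=CC(C)(C)OC1=O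
A3 | alternative 1 | 8,8-dimethyl-4-oxo-2-phenyl-4H,8H-pyrano[2,3-f]chromene-10-carboxylic acid | OC(=O)C1=CC(C)(C)Oc2ccc3c(=O)cc(-c4ccccc4)oc3c21
A4 | alternative 2 | 3-methoxy-2-(trimethylsilyl)phenyl trifluoromethanesulfonate | COc1cccc(OS(=O)(=O)C(F)(F)F)c1[Si](C)(C)C
A5 | alternative 2 | 3-methylbut-2-enoic acid | CC(C)=CC(=O)O
A6 | alternative 2 | 5-methoxy-2,2-dimethylchroman-4-one | COc1cccc2OC(C)(C)CC(=O)c12
A7 | alternative 3 | methyl 6,6-dimethoxy-4-oxo-3-(4-oxo-6-phenyl-4H-pyran-2-yl)hexanoate (racemic) | COC(=O)CC(C(=O)CC(OC)OC)c1cc(=O)cc(-c2ccccc2)o1
A8 | alternative 3 | methyl 2-(7-hydroxy-4-oxo-2-phenyl-4H-chromen-8-yl)acetate | COC(=O)Cc1c(O)ccc2c(=O)cc(-c3ccccc3)oc12
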